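**Retrosynthetic overview**
- The target is (3R)-7,4'-dihydroxy-6,3'-diprenylisoflavanone. Its only stereocentre (C3) is set last, by hydride delivery to C2 and face-selective protonation at C3 of the achiral isoflavone, as isoflavone reductase does.
- The two prenyl groups come from a double C-prenylation of 6,3'-dibromodaidzein. The bromides mark the prenyltransferase positions and survive the oxidative chemistry that prenyl alkenes would not.
- The isoflavone skeleton comes from a flavanone by oxidative 2,3-aryl shift (isoflavone synthase logic). The flavanone comes from a 2'-hydroxychalcone by 6-endo oxa-Michael closure (chalcone isomerase logic). Both happen in one flask.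
- The chalcone comes from a Claisen–Schmidt condensation of two bought bromoarenes.
- Ring order: rings A and B are bought; ring C is the only ring formed (step 2), and the aryl shift then takes place on the formed ring.

Assumption: 1 is bought as a catalogue compound, and step 5 is written for the catalyst enantiomer that gives the (3R) product, the first run showing which one that is.

Step 1
Reactants: 1 1-(5-bromo-2-hydroxy-4-methoxyphenyl)ethan-1-one; 2 3-bromo-4-methoxybenzaldehyde
Product: 3 (E)-1-(5-bromo-2-hydroxy-4-methoxyphenyl)-3-(3-bromo-4-methoxyphenyl)prop-2-en-1-one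
Conditions: KOH (50% aq, 5 equiv), EtOH, 25 °C, 36 h; then aq HCl to pH 3
Reagents that add atoms: none
Why: Claisen–Schmidt (crossed aldol) condensation, in which the non-enolisable aldehyde is attacked by the methyl ketone enolate and the aldol dehydrates to the conjugated E-enone, while aryl bromides and methyl ethers are inert to KOH (any flavanone formed alongside is also a substrate for step 2).

Step 2
Reactants: 3 (E)-1-(5-bromo-2-hydroxy-4-methoxyphenyl)-3-(3-bromo-4-methoxyphenyl)prop-2-en-1-one
Product: 6 6-bromo-3-(3-bromo-4-methoxyphenyl)-7-methoxy-4H-chromen-4-one, via flavanone 4 (not isolated), via C3 iodane 5 (not isolated)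
Conditions: TsOH·H2O (0.3 equiv), MeCN, 80 °C, 6 h; then PhI(OH)OTs (1.3 equiv), 80 °C, 3 h
Reagents that add atoms: none
Why: Acid-catalysed 6-endo oxa-Michael addition (chalcone–flavanone isomerisation) closes ring C to give 4, whose enol is captured at C3 by the trivalent iodine reagent to give the trans iodane 5; in its diaxial conformer the electron-rich 4-methoxyaryl ring migrates from C2 to C3 with loss of PhI (hypervalent-iodine oxidative 1,2-aryl shift through a phenonium ion), and the C2 oxocarbenium ion loses the C3 proton to give the isoflavone, the chalcone–flavanone equilibrium being drained as 4 is consumed.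

Step 3
Reactants: 6 6-bromo-3-(3-bromo-4-methoxyphenyl)-7-methoxy-4H-chromen-4-one
Product: 7 6-bromo-3-(3-bromo-4-hydroxyphenyl)-7-hydroxy-4H-chromen-4-one
Conditions: BBr3 (6 equiv), CH2Cl2, −78 to 25 °C, 16 h; then H2O
Reagents that add atoms: none
Why: BBr3 cleavage of aryl methyl ethers (bromide attacks the O-methyl carbon of each boron-complexed ether), carried out before any acid-sensitive prenyl group or stereocentre is present; the chromone and aryl bromides are stable.

Step 4
Reactants: 7 6-bromo-3-(3-bromo-4-hydroxyphenyl)-7-hydroxy-4H-chromen-4-one; 8 4,4,5,5-tetramethyl-2-(3-methylbut-2-en-1-yl)-1,3,2-dioxaborolane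
Product: 9 7-hydroxy-3-[4-hydroxy-3-(3-methylbut-2-en-1-yl)phenyl]-6-(3-methylbut-2-en-1-yl)-4H-chromen-4-one
Conditions: 8 (3 equiv), PdCl2(dppf) (10 mol %; dppf = 1,1'-bis(diphenylphosphino)ferrocene), K3PO4 (6 equiv), 1,4-dioxane/H2O 5:1, 80 °C, 12 h, degassed
Reagents that add atoms: none
Why: Double Suzuki–Miyaura cross-coupling, in which zerovalent palladium inserts into each C–Br bond, the phosphate-activated prenyl boronate transmetalates, and reductive elimination from the less hindered terminus of the allyl–palladium intermediate gives the linear prenyl groups at C6 and C3'; the free phenols are carried as phenoxides and the isoflavone tolerates the mild base.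

Step 5
Reactants: 9 7-hydroxy-3-[4-hydroxy-3-(3-methylbut-2-en-1-yl)phenyl]-6-(3-methylbut-2-en-1-yl)-4H-chromen-4-one
Product: 11 (3R)-7-hydroxy-3-[4-hydroxy-3-(3-methylbut-2-en-1-yl)phenyl]-6-(3-methylbut-2-en-1-yl)-2,3-dihydro-4H-chromen-4-one, via enol 10 (not isolated)
Conditions: 3,3'-bis(2,4,6-triisopropylphenyl)-1,1'-binaphthyl-2,2'-diyl N-triflylphosphoramide (10 mol %; its enantiomer chosen for 3R), diethyl 2,6-dimethyl-1,4-dihydropyridine-3,5-dicarboxylate (1.3 equiv), toluene/CHCl3 3:1, 5 Å molecular sieves, 25 °C, dark; direct filtration through silica, no basic work-up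
Reagents that add atoms: none
Why: Proposed new method: the strongly acidic chiral phosphoramide protonates the chromone carbonyl of 9 to a 4-hydroxybenzopyrylium ion paired with the chiral anion, the Hantzsch ester (an NADPH surrogate) transfers hydride to C2 to give enol 10, and the catalyst, hydrogen-bonded to the enol OH, then protonates C3 on one face to set (3R); the closest known reaction types are the chiral phosphoric acid/Hantzsch ester transfer hydrogenation of 3-substituted quinolines (1,4-hydride addition followed by enantioselective protonation) and the chiral N-triflyl phosphoramide-catalysed enantioselective protonation of silyl enol ethers of 2-aryl cycloalkanones, and a Hantzsch ester does not reduce prenyl alkenes, phenols or the product aryl ketone.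

**Compound list**
1 | 1-(5-bromo-2-hydroxy-4-methoxyphenyl)ethan-1-one | CC(=O)c1cc(Br)c(OC)cc1O | starting material
2 | 3-bromo-4-methoxybenzaldehyde | COc1ccc(C=O)cc1Br | starting material
3 | (E)-1-(5-bromo-2-hydroxy-4-methoxyphenyl)-3-(3-bromo-4-methoxyphenyl)prop-2-en-1-one | COc1ccc(/C=C/C(=O)c2cc(Br)c(OC)cc2O)cc1Br | intermediate
4 | racemic 6-bromo-2-(3-bromo-4-methoxyphenyl)-7-methoxy-2,3-dihydro-4H-chromen-4-one (flavanone) | COc1ccc(C2CC(=O)c3cc(Br)c(OC)cc3O2)cc1Br | intermediate (not isolated)
5 | racemic 2,3-trans-6-bromo-2-(3-bromo-4-methoxyphenyl)-7-methoxy-3-[phenyl(tosyloxy)-λ3-iodanyl]-2,3-dihydro-4H-chromen-4-one | COc1ccc(C2Oc3cc(OC)c(Br)cc3C(=O)C2I(OS(=O)(=O)c2ccc(C)cc2)c2ccccc2)cc1Br | intermediate (not isolated)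
6 | 6-bromo-3-(3-bromo-4-methoxyphenyl)-7-methoxy-4H-chromen-4-one | COc1ccc(-c2coc3cc(OC)c(Br)cc3c2=O)cc1Br | intermediate
7 | 6-bromo-3-(3-bromo-4-hydroxyphenyl)-7-hydroxy-4H-chromen-4-one (6,3'-dibromodaidzein) | Oc1ccc(-c2coc3cc(O)c(Br)cc3c2=O)cc1Br | intermediate
8 | 4,4,5,5-tetramethyl-2-(3-methylbut-2-en-1-yl)-1,3,2-dioxaborolane (prenylboronic acid pinacol ester) | CC(C)=CCB1OC(C)(C)C(C)(C)O1 | starting material
9 | 7-hydroxy-3-[4-hydroxy-3-(3-methylbut-2-en-1-yl)phenyl]-6-(3-methylbut-2-en-1-yl)-4H-chromen-4-one | CC(C)=CCc1cc(-c2coc3cc(O)c(CC=C(C)C)cc3c2=O)ccc1O | intermediate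
10 | 3-[4-hydroxy-3-(3-methylbut-2-en-1-yl)phenyl]-6-(3-methylbut-2-en-1-yl)-2H-chromene-4,7-diol (enol) | CC(C)=CCc1cc(C2=C(O)c3cc(CC=C(C)C)c(O)cc3OC2)ccc1O | intermediate (not isolated)
11 | (3R)-7-hydroxy-3-[4-hydroxy-3-(3-methylbut-2-en-1-yl)phenyl]-6-(3-methylbut-2-en-1-yl)-2,3-dihydro-4H-chromen-4-one | CC(C)=CCc1cc([C@@H]2COc3cc(O)c(CC=C(C)C)cc3C2=O)ccc1O | target

**Summary**
Total step count: 5. Longest linear sequence: 5 steps (from 1 or 2 to 11).

The three steps most likely to fail:

Step 5 (highest risk). The reduction has no direct precedent on an isoflavone. The enantioselectivity and its sense are unproven, the strong acid could slowly racemise C3 or cyclise an ortho-prenyl phenol, and 1,2-reduction could compete. The fallback sets out from 9 and comes back at 11. Compound 9 is silylated (TBSCl, imidazole, DMF) to the bis(tert-butyldimethylsilyl) ether of 9 F1. Asymmetric transfer hydrogenation with RuCl[(R,R)-TsDPEN](p-cymene) in HCO2H/Et3N reduces C2=C3 and then the ketone, with dynamic kinetic resolution of the base-labile C3 centre. The (R,R) catalyst gives the (4R) benzylic alcohol and the cis relationship, so the product is the (3R,4R)-cis-isoflavan-4-ol bis-silyl ether F2. Dess–Martin periodinane (CH2Cl2, 0 °C, no base) oxidises the alcohol back to the (3R)-isoflavanone bis-silyl ether F3 without touching C3. HF·pyridine in THF at 0 °C then removes both silyl groups to give 11.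

Step 2. The trivalent iodine reagent can dehydrogenate the flavanone to the flavone instead of inducing the aryl shift (the 3'-bromine lowers the migratory aptitude a little). Unreacted chalcone could also be oxidised directly, for example to an aurone. The fallback sets out from 3 and comes back at 6, and puts the aryl shift before ring closure. Chalcone 3 is treated with trivalent thallium nitrate, Tl(NO3)3·3H2O, in MeOH/HC(OMe)3 at 25 °C to give the rearranged acetal 1-(5-bromo-2-hydroxy-4-methoxyphenyl)-2-(3-bromo-4-methoxyphenyl)-3,3-dimethoxypropan-1-one F4. Heating F4 in 10% HCl/MeOH cyclises it and eliminates methanol to give 6.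

Step 4. Oxidative addition into two electron-rich bromophenoxides may be slow, and some branched (reverse-prenyl) isomer may form. The fallback sets out from 7 and comes back at 9, and builds the prenyl groups in two stages. A double Stille coupling of 7 with allyltributylstannane (Pd(PPh3)4, DMF, 100 °C, neutral conditions) gives 7-hydroxy-3-[4-hydroxy-3-(prop-2-en-1-yl)phenyl]-6-(prop-2-en-1-yl)-4H-chromen-4-one F5; a symmetrical allyl group has no regiochemistry issue. Cross-metathesis of F5 with excess 2-methylbut-2-ene (second-generation Grubbs catalyst, CH2Cl2, 40 °C) converts both allyl groups into prenyl groups to give 9.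

**Further compounds**
F1 | step 5 | 7-(tert-butyldimethylsilyloxy)-3-[4-(tert-butyldimethylsilyloxy)-3-(3-methylbut-2-en-1-yl)phenyl]-6-(3-methylbut-2-en-1-yl)-4H-chromen-4-one | CC(C)=CCc1cc(-c2coc3cc(O[Si](C)(C)C(C)(C)C)c(CC=C(C)C)cc3c2=O)ccc1O[Si](C)(C)C(C)(C)C
F2 | step 5 | (3R,4R)-7-(tert-butyldimethylsilyloxy)-3-[4-(tert-butyldimethylsilyloxy)-3-(3-methylbut-2-en-1-yl)phenyl]-6-(3-methylbut-2-en-1-yl)-3,4-dihydro-2H-chromen-4-ol (cis) | CC(C)=CCc1cc([C@@H]2COc3cc(O[Si](C)(C)C(C)(C)C)c(CC=C(C)C)cc3[C@@H]2O)ccc1O[Si](C)(C)C(C)(C)C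
F3 | step 5 | (3R)-7-(tert-butyldimethylsilyloxy)-3-[4-(tert-butyldimethylsilyloxy)-3-(3-methylbut-2-en-1-yl)phenyl]-6-(3-methylbut-2-en-1-yl)-2,3-dihydro-4H-chromen-4-one | CC(C)=CCc1cc([C@@H]2COc3cc(O[Si](C)(C)C(C)(C)C)c(CC=C(C)C)cc3C2=O)ccc1O[Si](C)(C)C(C)(C)C
F4 | step 2 | racemic 1-(5-bromo-2-hydroxy-4-methoxyphenyl)-2-(3-bromo-4-methoxyphenyl)-3,3-dimethoxypropan-1-one | COC(OC)C(C(=O)c1cc(Br)c(OC)cc1O)c1ccc(OC)c(Br)c1
F5 | step 4 | 7-hydroxy-3-[4-hydroxy-3-(prop-2-en-1-yl)phenyl]-6-(prop-2-en-1-yl)-4H-chromen-4-one | C=CCc1cc(-c2coc3cc(O)c(CC=C)cc3c2=O)ccc1O
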